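## Structural features

Betaethrin E is an achiral diaryl ether: two tetrasubstituted benzene rings joined by one oxygen. Ring A carries, on three adjacent carbons, the palmitoyloxymethyl group, the ether oxygen and a free phenol, with a methoxy group para to the ether carbon. Ring B is a methyl salicylate whose ester-bearing carbon lies between the ether-bearing carbon and a phenol carbon, with a methyl group para to the ester. The target has no stereocenter, so none stand next to each other; the only one met on the way is a transient spiro carbon that is erased again. The fragile groups are the benzylic fatty ester (alkoxide methanolysis, acid ionisation, hydrogenolysis), the salicylate methyl ester and the two electron-rich phenols. The real difficulty is the ether bond: the ring A carbon that bears it is flanked on both sides (OH and CH2O) and both rings are electron-rich, so arylation of a phenol is unattractive. A second difficulty is telling one primary alcohol from two phenols when the C16 acyl group is introduced. The key step exploits the unit ether O / ring A carbon / ring B ester carbon, which together with two ortho carbons of ring B is O1–C2–C3 of a benzofuran-3(2H)-one: C2 becomes the ether-bearing carbon of ring A, C3 the ester carbon, and ring A is built on C2 by a spiro-aldol closure.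

## Logic of the disconnections

**21 to 20.** The two aryl–O–CH2OMe acetal bonds are the last to be cut in the forward sense. Both phenols stay under the same acetal to the end, so the esterification meets a single hydroxyl group and one operation frees both phenols. The forward step must spare the benzylic ester C–O bond, the methyl ester and the aryl methyl ether, which points to an aprotic Lewis acid with a thiol and away from a protic acid in an alcohol.

**20 to 18 and 19, then 18 to 17.** The ester C–O bond between the benzylic oxygen and the acyl carbon is cut, and the alcohol of 18 is traced to the silyl ether of 17. The long-chain ester therefore enters after every strongly basic step. The desilylation must not let a benzylic alkoxide reach the neighbouring ring B ester.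

**17 to 15 by way of 16.** The acetal on the ring A oxygen is removed, and the bond between the ring B ester carbon and the ether-bearing ring A carbon is re-formed. The ester becomes a ring ketone, the ring A phenol becomes a dienone carbonyl, and ring A loses its aromaticity. The gain is that the diaryl ether oxygen now sits on an sp3 carbon of a five-membered ring, so the hardest bond of the target never has to be made by arylation. In the forward step the alkoxide must attack the five-ring ketone and not the dienone carbonyl; only the former cleavage expels an aromatic phenoxide. That phenoxide is capped in the same flask, which removes the phenol/alcohol selectivity problem.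

**15 to 13 (key disconnection).** The ring A bond between the spiro carbon and the CH2O-bearing carbon is cut, with formal addition of water across the adjacent double bond. Ring A opens to a six-carbon chain attached through its acyl carbon to C2 of the bicyclic ketone; one ring and one quaternary centre are removed. The forward step needs C2, not the chain methylene, as nucleophile and the remote chain ketone, not the ring ketone, as electrophile.

**13 to 7 and 12.** The bond between C2 and the acyl carbon is cut. The whole chain (acyl carbon, enol ether, ketone, protected primary alcohol) is already stored in 12, including the cis relation of acyl carbon and CH2 across the enol ether. The union is convergent. The enolate must attack the lactone carbonyl of 12 and not its two conjugate positions.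

**7 to 4, 4 to 2 and 3, 2 to 1.** A carboxyl group is put back on C2 of 7 and the bond from C2 to the ring carbonyl carbon is cut, giving 4. Cutting the alkyl–oxygen bond of 4 gives 2 and 3, and removing the acetal from 2 gives 1. The bond that ends as the diaryl ether is thus made by SN2 at a primary carbon; of 3 only the CH2 carbon survives, as the ether-bearing carbon of ring A. Because 1 is symmetrical, protecting one phenol raises no regiochemical question. The decarboxylation must leave the acetal intact.

**12 to 11, 10, 9 and 8.** The Si–O bond is cut, the CH2OH group is traced through the aldehyde to the ring methyl group, and the enol ether methyl to the 4-hydroxyl. Five ring carbons of ring A and its CH2O carbon come from 8. The demand is oxidation of the methyl group without damage to the pyrone.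

## Other disconnections considered

**Alternative 1:** The cut removes, on ring B, both the ether C–O bond and the bond from the neighbouring ring carbon to the ester carbon, so ring B becomes an aryne and ring A an aryl methyl carbonate.
- *Forward step:* CsF would release 3-(methoxymethoxy)-5-methylbenzyne from the silyl triflate A1. The aryl-bound oxygen of carbonate A2 adds to the aryne carbon remote from the acetal oxygen, and the aryl anion formed next to that oxygen takes over the methoxycarbonyl group. This net insertion into the O–C(=O) bond gives A3, which has the constitution of 17.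
- *In favour:* both ortho bonds of ring B are made in one operation and no ring is opened or closed. The usual preference of 3-alkoxyarynes for attack at the remote carbon fits the required orientation. The union is fully convergent, and A3 enters the same last three steps as 17 with no dearomatised, base-sensitive intermediate.
- *Against:* A2 must be made from phenol A4, a 1,2,3,5-tetrasubstituted arene with three different oxygen functions that needs its own synthesis, and A1 needs several steps too. The carbonate oxygen is a weak nucleophile flanked by two ortho substituents. Fluoride can attack the carbonate carbonyl instead, and the phenoxide released can add to the aryne and be protonated, giving the ether without the ester. Aryne insertion into O–C(=O) bonds is less secure than into N–C(=O) or C–C(=O) bonds.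
- *Comparison:* structurally, both plans avoid substitution on an intact electron-rich ring B, the alternative through an sp carbon, the chosen plan through an sp3 carbon. Mechanistically, the chosen plan runs on enolate steps that each end in a thermodynamic sink, whereas the alternative depends on the relative rates at which several nucleophiles capture a short-lived aryne. In convergence the alternative is the better plan, and in the steps after the union it is the equal of the chosen one. In total step count it should not be shorter, because two substituted arenes must be built separately.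

**Alternative 2:** The cut takes ring A apart at three C–C bonds: the two at the phenol carbon and the one between the methoxy-bearing carbon and the CH next to the CH2O-bearing carbon. This leaves a diazo enone that already carries the aryloxy group, and a two-carbon alkyne.
- *Forward step:* irradiation of A5 would cause Wolff rearrangement to an aryloxy vinylketene, which adds methoxyacetylene A6 in a [2+2] sense. Four-electron opening of the cyclobutenone, six-electron ring closure and tautomerisation give phenol A7, which has the constitution of 16.
- *In favour:* the meta relation of OH and OMe and the positions of the ether and CH2O groups follow from the connectivity of the partners. The ether bond is again made at a non-aromatic carbon, by conjugate addition of 2 to an ynone, so the plan shares the central idea of the chosen one and could start from the same 2. The ring B ester is never disturbed.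
- *Against:* A5 combines a diazo ketone with a β-aryloxy enone and would come from diazo transfer on a sensitive methyl ketone. A6 is volatile and unstable and must be prepared before use. The cascade is photochemical and has four consecutive pericyclic events, each of which can be diverted, for example by capture of the ketene by a nucleophile. A7 has a free ring A phenol beside a silyl ether, so the phenol/alcohol problem is left to later steps.
- *Comparison:* structurally the alternative is the equal of the chosen plan, since it arrives at the compound that step 10 passes through. It is the better plan in that ring A is aromatic as soon as it forms and no strong nucleophile is needed late. Mechanistically it trades two-electron enolate chemistry for a light-driven ketene cascade that is harder to scale. No gain in step count is expected: about five steps from 2 to A5, against four steps on the main line from 2 to 15.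

**Alternative 3:** The cut opens ring B at two C–C bonds: the one between the methyl-bearing carbon and the CH leading to the phenol carbon, and the one between the phenol carbon and the ester-bearing carbon. Four ring carbons then come from a 2-pyrone and two from a ketene acetal.
- *Forward step:* the 4-aryloxy pyrone ester A8 would react with ketene bis(trimethylsilyl) acetal A9. The CH2 terminus bonds to C6 of the pyrone and the acetal carbon to C3; the bridged lactone loses CO2, and loss of Me3SiOH with desilylation on work-up leaves salicylate A10.
- *In favour:* the polarity of the pyrone fixes the orientation, so the phenol appears next to the ester. The ring B phenol is born free and chelated to the ester, where it is a poor nucleophile and may need no protecting group; this is a real advantage over the chosen plan. The ether bond is made by addition–elimination of A4 at C4 of a pyrone, a vinylogous acyl substitution and not an arylation.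
- *Against:* the hindered phenol A4 is needed again and costs a multistep synthesis. The 4-aryloxy group donates into the pyrone and makes it a less willing electron-poor diene, and C3 and C4 are both fully substituted, so forcing conditions are likely. Ketene silyl acetals can also add to the ester or transfer silicon to oxygen. The silyl ether and acetal on ring A would have to survive the heat.
- *Comparison:* structurally the plans mirror each other: the alternative builds ring B on a finished ring A, the chosen plan builds ring A on a finished ring B, and both make the ether bond at a non-aromatic carbon. The chosen plan has the easier aromatic starting material, because ring B is symmetrical in 1 whereas ring A in A4 is not. Mechanistically the cycloaddition–extrusion sequence is as well founded as the aldol and retro-Claisen pair. In protecting-group economy on ring B the alternative is the better; in step count it should be the longer because of A4.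

Key step: step 9

Remark on the chemistry: the structures of 13 and 15 map atom for atom onto the target and are used unchanged; 13 is drawn as the triketone but should exist largely as its chelated enol (a 2-acyl-3-hydroxybenzofuran), and 13, 14 and 15 are racemic, which is without consequence because the spiro carbon becomes an aromatic carbon in step 10.

## Route

Step 1
Reactants: 1 methyl 2,6-dihydroxy-4-methylbenzoate
Product: 2 methyl 2-hydroxy-6-(methoxymethoxy)-4-methylbenzoate
Conditions: MOMCl (1.05 equiv), i-Pr2NEt, CH2Cl2, 0 °C to rt
Reagents that add atoms: chloromethyl methyl ether (MOMCl), COCCl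
Why: O-alkylation of one of two equivalent phenols to the acetal; once one has reacted, the other is held in a strong hydrogen bond to the ester carbonyl and should react much more slowly, so one equivalent should stop at the mono-ether. No stereocenter is formed.

Step 2
Reactants: 2 methyl 2-hydroxy-6-(methoxymethoxy)-4-methylbenzoate; 3 methyl bromoacetate
Product: 4 methyl 2-(2-methoxy-2-oxoethoxy)-6-(methoxymethoxy)-4-methylbenzoate
Conditions: K2CO3, DMF, 50 °C
Reagents that add atoms: none
Why: Williamson ether synthesis; the phenoxide displaces bromide from the primary α-halo ester by SN2. This ordinary alkyl aryl ether bond is the one that ends as the hindered diaryl ether bond of the target.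

Step 3
Reactants: 4 methyl 2-(2-methoxy-2-oxoethoxy)-6-(methoxymethoxy)-4-methylbenzoate
Product: 7 4-(methoxymethoxy)-6-methyl-1-benzofuran-3(2H)-one, via Dieckmann β-keto ester 5 (not isolated), via β-keto acid 6 (not isolated)
Conditions: NaOMe, MeOH, 65 °C; then 2 M NaOH (aq), 80 °C; then AcOH to pH 5, 50 °C
Reagents that add atoms: none
Why: Dieckmann condensation (5-exo-trig attack of the aryloxyacetate enolate on the neighbouring benzoate, driven by formation of the stabilised enolate of 5), followed by saponification and decarboxylation of the β-keto acid 6 on mild acidification. The acetal is stable to base and to pH 5, and the ketone is released only at the end, which limits its self-condensation.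

Step 4
Reactants: 8 4-hydroxy-6-methyl-2H-pyran-2-one
Product: 9 4-methoxy-6-methyl-2H-pyran-2-one
Conditions: Me2SO4, K2CO3, acetone, reflux
Reagents that add atoms: dimethyl sulfate, COS(=O)(=O)OC
Why: O-methylation of the vinylogous acid; under carbonate and dimethyl sulfate in acetone the ambident anion is expected to be alkylated on the 4-oxygen to give the 4-methoxy-2-pyrone.

Step 5
Reactants: 9 4-methoxy-6-methyl-2H-pyran-2-one
Product: 10 4-methoxy-2-oxo-2H-pyran-6-carbaldehyde
Conditions: SeO2, 1,4-dioxane, 150 °C (sealed tube)
Reagents that add atoms: selenium dioxide, O=[Se]=O
Why: Riley oxidation; the 6-methyl group is vinylogously activated by the lactone carbonyl and is the only allylic position, so ene reaction and [2,3]-shift with SeO2 should take it to the aldehyde.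

Step 6
Reactants: 10 4-methoxy-2-oxo-2H-pyran-6-carbaldehyde
Product: 11 6-(hydroxymethyl)-4-methoxy-2H-pyran-2-one
Conditions: NaBH4, MeOH–THF, 0 °C
Reagents that add atoms: none
Why: Chemoselective hydride 1,2-reduction of the aldehyde; the vinylogous carbonate carbonyl of the pyrone is far less electrophilic and should survive a short reaction at 0 °C.

Step 7
Reactants: 11 6-(hydroxymethyl)-4-methoxy-2H-pyran-2-one
Product: 12 4-methoxy-6-({[tri(propan-2-yl)silyl]oxy}methyl)-2H-pyran-2-one
Conditions: TIPSCl, imidazole, DMF, rt
Reagents that add atoms: chlorotri(propan-2-yl)silane (TIPSCl), CC(C)[Si](Cl)(C(C)C)C(C)C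
Why: Silylation of the primary alcohol; the bulky silyl ether withstands the enolate, carbonate and methoxide steps that follow and shields the neighbouring CH2 from deprotonation.

Step 8
Reactants: 7 4-(methoxymethoxy)-6-methyl-1-benzofuran-3(2H)-one; 12 4-methoxy-6-({[tri(propan-2-yl)silyl]oxy}methyl)-2H-pyran-2-one
Product: 13 2-[(2E)-3-methoxy-5-oxo-6-{[tri(propan-2-yl)silyl]oxy}hex-2-enoyl]-4-(methoxymethoxy)-6-methyl-1-benzofuran-3(2H)-one (racemic)
Conditions: 7, LiN(SiMe3)2 (1.05 equiv), THF, −78 °C; then 12, −78 to −20 °C; AcOH quench at −78 °C
Reagents that add atoms: none
Why: Claisen-type C-acylation of the lithium enolate of 7 by the lactone carbonyl of 12 with ring opening; the dienolate released takes the now very acidic C2 proton, so the chelated lithium β-diketonate is the sink and one equivalent of base suffices. The enolate of 7 (an aromatic 3-oxidobenzofuran) should be too weak a base to deprotonate the CH2OSi group of 12, and the enol ether geometry (acyl carbon and CH2 cis, 2E) is inherited from the ring. C2 is formed racemic and is enolised in any case; material that has already closed to 14 converges in step 9.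

Step 9
Reactants: 13 2-[(2E)-3-methoxy-5-oxo-6-{[tri(propan-2-yl)silyl]oxy}hex-2-enoyl]-4-(methoxymethoxy)-6-methyl-1-benzofuran-3(2H)-one
Product: 15 4'-methoxy-4-(methoxymethoxy)-6-methyl-6'-({[tri(propan-2-yl)silyl]oxy}methyl)-3H-spiro[1-benzofuran-2,1'-cyclohexa[3,5]diene]-2',3-dione (racemic), via aldol adduct 14 (not isolated)
Conditions: K2CO3 (1.2 equiv), 4 Å molecular sieves, MeCN, 0 to 40 °C
Reagents that add atoms: none
Why: K2CO3 removes the C2 proton, the most acidic one because it lies between the ring ketone and the acyl carbonyl, and the enolate carbon adds to the isolated chain ketone, which is activated by its α-silyloxy group, to give 14. Deprotonation of the ring CH2 of 14 through the vinylogous ester then expels hydroxide (E1cB) and gives the conjugated 2,4-dienone 15; the aldol addition is reversible but the loss of water is not, so material should drain to 15. The closest known reaction type is the intramolecular aldol condensation of a 1,3-dicarbonyl carbon onto a ketone, as used for spiro rings of grisan type. Ring A closes in a 6-exo-trig mode at the ketone (6-enolexo with respect to the ring enolate), and the cis arrangement of acyl carbon and CH2 on the enol ether holds the ketone within reach. The spiro carbon is the one new stereocenter; nothing controls it, 15 is racemic, and this is irrelevant because the centre becomes aromatic in step 10, while the carbinol centre of 14 disappears on dehydration. The step needs site selectivity between two six-membered aldol closures: with about one equivalent of mild base only C2 is deprotonated, the ring carbonyl is then part of the enolate and cannot act as electrophile for the chain methylene (which would lead to a dibenzofuran), and the acyl carbonyl is deactivated as part of the same enolate and as a vinylogous ester. The sieves take up the water so that no hydroxide opens 15.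

Step 10
Reactants: 15 4'-methoxy-4-(methoxymethoxy)-6-methyl-6'-({[tri(propan-2-yl)silyl]oxy}methyl)-3H-spiro[1-benzofuran-2,1'-cyclohexa[3,5]diene]-2',3-dione
Product: 17 methyl 2-[4-methoxy-2-(methoxymethoxy)-6-({[tri(propan-2-yl)silyl]oxy}methyl)phenoxy]-6-(methoxymethoxy)-4-methylbenzoate, via ring A phenoxide 16 (not isolated)
Conditions: NaOMe (1.1 equiv), MeOH–THF, 0 °C; evaporate; then MOMCl (1.5 equiv), DMF, 0 °C to rt
Reagents that add atoms: sodium methoxide, [Na+].[O-]C; chloromethyl methyl ether (MOMCl), COCCl
Why: Retro-Claisen cleavage of a non-enolisable 1,3-dicarbonyl: methoxide adds to the strained five-ring ketone and the C–C bond to the spiro carbon breaks because the leaving carbanion is the aromatic phenoxide of ring A, which sets the ring B methyl ester and erases the stereocenter. Attack at the dienone carbonyl would not aromatise ring A and should not compete. The phenoxide is then O-alkylated in the same flask (Williamson), so no free phenol is present when the acyl chloride is used.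

Step 11
Reactants: 17 methyl 2-[4-methoxy-2-(methoxymethoxy)-6-({[tri(propan-2-yl)silyl]oxy}methyl)phenoxy]-6-(methoxymethoxy)-4-methylbenzoate
Product: 18 methyl 2-[2-(hydroxymethyl)-4-methoxy-6-(methoxymethoxy)phenoxy]-6-(methoxymethoxy)-4-methylbenzoate
Conditions: Bu4NF, AcOH (1:1), THF, 0 °C to rt
Reagents that add atoms: none
Why: Fluoride-driven cleavage of the Si–O bond; buffering with AcOH keeps the benzylic oxygen protonated so that it cannot attack the ring B methyl ester to form an eight-membered lactone. The acetals and esters are inert to these conditions.

Step 12
Reactants: 18 methyl 2-[2-(hydroxymethyl)-4-methoxy-6-(methoxymethoxy)phenoxy]-6-(methoxymethoxy)-4-methylbenzoate; 19 palmitoyl chloride (hexadecanoyl chloride)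
Product: 20 methyl 2-{2-[(hexadecanoyloxy)methyl]-4-methoxy-6-(methoxymethoxy)phenoxy}-6-(methoxymethoxy)-4-methylbenzoate
Conditions: 19 (1.2 equiv), Et3N, DMAP (cat.), CH2Cl2, 0 °C
Reagents that add atoms: none
Why: Nucleophilic acyl substitution with acyl-pyridinium catalysis; the primary alcohol is the only hydroxyl group in 18, so no chemoselectivity is required.

Step 13
Reactants: 20 methyl 2-{2-[(hexadecanoyloxy)methyl]-4-methoxy-6-(methoxymethoxy)phenoxy}-6-(methoxymethoxy)-4-methylbenzoate
Product: 21 Betaethrin E, methyl 2-{2-[(hexadecanoyloxy)methyl]-6-hydroxy-4-methoxyphenoxy}-6-hydroxy-4-methylbenzoate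
Conditions: ZnBr2, n-PrSH, CH2Cl2, 0 °C
Reagents that add atoms: none
Why: Lewis acid–thiol cleavage of both aryl methoxymethyl acetals; ZnBr2 activates the acetal and the thiol takes the methoxymethyl group. The medium is aprotic and non-hydrolytic and the contact time short, so the benzylic palmitate, the methyl ester and the aryl methyl ether should be left alone.

## Compound list

1 | methyl 2,6-dihydroxy-4-methylbenzoate | COC(=O)c1c(O)cc(C)cc1O | starting material
2 | methyl 2-hydroxy-6-(methoxymethoxy)-4-methylbenzoate | COC(=O)c1c(O)cc(C)cc1OCOC | intermediate
3 | methyl bromoacetate | COC(=O)CBr | starting material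
4 | methyl 2-(2-methoxy-2-oxoethoxy)-6-(methoxymethoxy)-4-methylbenzoate | COC(=O)COc1cc(C)cc(OCOC)c1C(=O)OC | intermediate
5 | methyl 3-hydroxy-4-(methoxymethoxy)-6-methyl-1-benzofuran-2-carboxylate (enol form of the β-keto ester, present as its sodium salt; not isolated) | COC(=O)c1oc2cc(C)cc(OCOC)c2c1O | intermediate
6 | 3-hydroxy-4-(methoxymethoxy)-6-methyl-1-benzofuran-2-carboxylic acid (not isolated) | OC(=O)c1oc2cc(C)cc(OCOC)c2c1O | intermediate
7 | 4-(methoxymethoxy)-6-methyl-1-benzofuran-3(2H)-one | Cc1cc(OCOC)c2C(=O)COc2c1 | intermediate
8 | 4-hydroxy-6-methyl-2H-pyran-2-one | CC1=CC(O)=CC(=O)O1 | starting material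
9 | 4-methoxy-6-methyl-2H-pyran-2-one | CC1=CC(OC)=CC(=O)O1 | intermediate
10 | 4-methoxy-2-oxo-2H-pyran-6-carbaldehyde | O=CC1=CC(OC)=CC(=O)O1 | intermediate
11 | 6-(hydroxymethyl)-4-methoxy-2H-pyran-2-one | OCC1=CC(OC)=CC(=O)O1 | intermediate
12 | 4-methoxy-6-({[tri(propan-2-yl)silyl]oxy}methyl)-2H-pyran-2-one | COC1=CC(=O)OC(CO[Si](C(C)C)(C(C)C)C(C)C)=C1 | intermediate
13 | 2-[(2E)-3-methoxy-5-oxo-6-{[tri(propan-2-yl)silyl]oxy}hex-2-enoyl]-4-(methoxymethoxy)-6-methyl-1-benzofuran-3(2H)-one (racemic, largely enolised) | Cc1cc(OCOC)c2C(=O)C(C(=O)/C=C(OC)\CC(=O)CO[Si](C(C)C)(C(C)C)C(C)C)Oc2c1 | intermediate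
14 | 6'-hydroxy-4'-methoxy-4-(methoxymethoxy)-6-methyl-6'-({[tri(propan-2-yl)silyl]oxy}methyl)-3H-spiro[1-benzofuran-2,1'-cyclohex[3]ene]-2',3-dione (racemic, mixture of diastereomers; not isolated) | COC1=CC(=O)C2(Oc3cc(C)cc(OCOC)c3C2=O)C(O)(CO[Si](C(C)C)(C(C)C)C(C)C)C1 | intermediate
15 | 4'-methoxy-4-(methoxymethoxy)-6-methyl-6'-({[tri(propan-2-yl)silyl]oxy}methyl)-3H-spiro[1-benzofuran-2,1'-cyclohexa[3,5]diene]-2',3-dione (racemic) | COC1=CC(=O)C2(Oc3cc(C)cc(OCOC)c3C2=O)C(CO[Si](C(C)C)(C(C)C)C(C)C)=C1 | intermediate
16 | methyl 2-[2-hydroxy-4-methoxy-6-({[tri(propan-2-yl)silyl]oxy}methyl)phenoxy]-6-(methoxymethoxy)-4-methylbenzoate (present as its sodium phenoxide; not isolated) | COC(=O)c1c(OCOC)cc(C)cc1Oc1c(CO[Si](C(C)C)(C(C)C)C(C)C)cc(OC)cc1O | intermediate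
17 | methyl 2-[4-methoxy-2-(methoxymethoxy)-6-({[tri(propan-2-yl)silyl]oxy}methyl)phenoxy]-6-(methoxymethoxy)-4-methylbenzoate | COC(=O)c1c(OCOC)cc(C)cc1Oc1c(CO[Si](C(C)C)(C(C)C)C(C)C)cc(OC)cc1OCOC | intermediate
18 | methyl 2-[2-(hydroxymethyl)-4-methoxy-6-(methoxymethoxy)phenoxy]-6-(methoxymethoxy)-4-methylbenzoate | COC(=O)c1c(OCOC)cc(C)cc1Oc1c(CO)cc(OC)cc1OCOC | intermediate
19 | palmitoyl chloride (hexadecanoyl chloride) | CCCCCCCCCCCCCCCC(=O)Cl | starting material
20 | methyl 2-{2-[(hexadecanoyloxy)methyl]-4-methoxy-6-(methoxymethoxy)phenoxy}-6-(methoxymethoxy)-4-methylbenzoate | CCCCCCCCCCCCCCCC(=O)OCc1cc(OC)cc(OCOC)c1Oc1cc(C)cc(OCOC)c1C(=O)OC | intermediate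
21 | Betaethrin E, methyl 2-{2-[(hexadecanoyloxy)methyl]-6-hydroxy-4-methoxyphenoxy}-6-hydroxy-4-methylbenzoate | CCCCCCCCCCCCCCCC(=O)OCc1cc(OC)cc(O)c1Oc1cc(C)cc(O)c1C(=O)OC | target

## Step count and least certain steps

Total step count: 13. Longest linear sequence: 10 steps (8 to 21, steps 4 to 13); the branch from 1 is 9 steps (steps 1 to 3 and 8 to 13).

**Step 9 (key step).**
- *Risk:* the aldol addition may revert faster than water is lost, because the elimination has to pass through deprotonation of a weakly acidic vinylogous methylene. While the open triketone waits, closure of the chain methylene onto the ring ketone (towards a dibenzofuran) or retro-acylation back to the pyrone can gain ground, and hydroxide from the released water could open the product early.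
- *Fallback, from 13 back to 15:* addition and elimination are separated. 13 is closed to 14 with Et3N in CH2Cl2 at 0 °C. The tertiary alcohol is trapped with (CF3CO)2O and pyridine at −20 °C as the tertiary trifluoroacetate F1. F1 is eliminated with DBU at 0 °C; the better leaving group makes the elimination fast and irreversible.

**Step 8.**
- *Risk:* attack of the enolate at the wrong site of the pyrone (conjugate addition at C6, or addition–elimination at C4 with loss of methoxide), proton transfer from the pyrone to the enolate, and self-condensation of the ketone.
- *Fallback, from 7 back to 13:* the chain is built in two C–C bond formations.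
  - 7 is C-acylated (LiN(SiMe3)2, THF, −78 °C) with 1-[(2E)-3-methoxybut-2-enoyl]-1H-benzotriazole F2, made from (E)-3-methoxybut-2-enoic acid, benzotriazole and SOCl2. This gives 2-[(2E)-3-methoxybut-2-enoyl]-4-(methoxymethoxy)-6-methyl-1-benzofuran-3(2H)-one F3.
  - F3 is deprotonated at C2 and at the terminal methyl group with LiN(i-Pr)2 (3.2 equiv, THF, −78 °C). The terminal carbanion of this vinylogous dianion is acylated with methyl {[tri(propan-2-yl)silyl]oxy}acetate F4, made from methyl glycolate and TIPSCl. The third equivalent of base takes up the proton of the new doubly activated CH2.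

**Step 3.**
- *Risk:* saponification may stall because the ester sits on an enolate, forcing harsher hydrolysis; the acetal may be lost during acidification; the product ketone may self-condense.
- *Fallback, from 2 back to 7:* the carboxyl group is removed under neutral conditions.
  - 2 is alkylated with allyl bromoacetate (K2CO3, DMF) to methyl 2-(methoxymethoxy)-4-methyl-6-[2-oxo-2-(prop-2-en-1-yloxy)ethoxy]benzoate F5.
  - Dieckmann closure with LiN(SiMe3)2 in THF at −78 °C gives prop-2-en-1-yl 3-hydroxy-4-(methoxymethoxy)-6-methyl-1-benzofuran-2-carboxylate F6.
  - Pd(PPh3)4 (cat.) with morpholine in THF at rt removes the allyl group, and the β-keto acid loses CO2 to give 7.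

**Step 10.**
- *Risk:* incomplete capping of the phenoxide, because residual methanol or methoxide consumes the chloromethyl ether; slow side reactions of the phenoxide while it waits.
- *Fallback, from 16 to 21:* the cap is dropped and the alcohol is told from the phenol by reagent choice.
  - The ring opening is quenched with NH4Cl and 16 is isolated.
  - Bu4NF/AcOH gives methyl 2-[2-hydroxy-6-(hydroxymethyl)-4-methoxyphenoxy]-6-(methoxymethoxy)-4-methylbenzoate F7.
  - Mitsunobu esterification with palmitic acid (PPh3, DIAD, THF, 0 °C) gives methyl 2-{2-[(hexadecanoyloxy)methyl]-6-hydroxy-4-methoxyphenoxy}-6-(methoxymethoxy)-4-methylbenzoate F8. The carboxylic acid is the more acidic pronucleophile, so the activated primary alcohol should be taken by palmitate and not by the phenol.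
  - ZnBr2 and n-PrSH in CH2Cl2 at 0 °C remove the remaining acetal to give 21.

**Step 13.**
- *Risk:* ionisation or thiolysis of the benzylic ester C–O bond under the Lewis acid (the ortho aryloxy group stabilises a benzylic cation), or slow cleavage of the ring A acetal, which lacks a chelating neighbour.
- *Fallback, from 18 to 21:* the order is reversed so that no deprotection follows the esterification.
  - 2 M HCl (aq) in THF at 40 °C removes both acetals from 18 and gives methyl 2-hydroxy-6-[2-hydroxy-6-(hydroxymethyl)-4-methoxyphenoxy]-4-methylbenzoate F9.
  - Vinyl palmitate with immobilised Candida antarctica lipase B in tert-butyl methyl ether at 40 °C acylates the primary alcohol and should leave both phenols alone.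

## Further compounds

F1 | step 9 | 4'-methoxy-4-(methoxymethoxy)-6-methyl-2',3-dioxo-6'-({[tri(propan-2-yl)silyl]oxy}methyl)-3H-spiro[1-benzofuran-2,1'-cyclohex[3]en]-6'-yl trifluoroacetate (racemic, mixture of diastereomers) | COC1=CC(=O)C2(Oc3cc(C)cc(OCOC)c3C2=O)C(OC(=O)C(F)(F)F)(CO[Si](C(C)C)(C(C)C)C(C)C)C1
F2 | step 8 | 1-[(2E)-3-methoxybut-2-enoyl]-1H-benzotriazole | C/C(OC)=C\C(=O)n1nnc2ccccc12
F3 | step 8 | 2-[(2E)-3-methoxybut-2-enoyl]-4-(methoxymethoxy)-6-methyl-1-benzofuran-3(2H)-one (racemic) | C/C(OC)=C\C(=O)C1Oc2cc(C)cc(OCOC)c2C1=O
F4 | step 8 | methyl {[tri(propan-2-yl)silyl]oxy}acetate | COC(=O)CO[Si](C(C)C)(C(C)C)C(C)C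
F5 | step 3 | methyl 2-(methoxymethoxy)-4-methyl-6-[2-oxo-2-(prop-2-en-1-yloxy)ethoxy]benzoate | C=CCOC(=O)COc1cc(C)cc(OCOC)c1C(=O)OC
F6 | step 3 | prop-2-en-1-yl 3-hydroxy-4-(methoxymethoxy)-6-methyl-1-benzofuran-2-carboxylate | C=CCOC(=O)c1oc2cc(C)cc(OCOC)c2c1O
F7 | step 10 | methyl 2-[2-hydroxy-6-(hydroxymethyl)-4-methoxyphenoxy]-6-(methoxymethoxy)-4-methylbenzoate | COC(=O)c1c(OCOC)cc(C)cc1Oc1c(CO)cc(OC)cc1O
F8 | step 10 | methyl 2-{2-[(hexadecanoyloxy)methyl]-6-hydroxy-4-methoxyphenoxy}-6-(methoxymethoxy)-4-methylbenzoate | CCCCCCCCCCCCCCCC(=O)OCc1cc(OC)cc(O)c1Oc1cc(C)cc(OCOC)c1C(=O)OC
F9 | step 13 | methyl 2-hydroxy-6-[2-hydroxy-6-(hydroxymethyl)-4-methoxyphenoxy]-4-methylbenzoate | COC(=O)c1c(O)cc(C)cc1Oc1c(CO)cc(OC)cc1O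
A1 | alternative 1 | 3-(methoxymethoxy)-5-methyl-2-(trimethylsilyl)phenyl trifluoromethanesulfonate | COCOc1cc(C)cc(OS(=O)(=O)C(F)(F)F)c1[Si](C)(C)C
A2 | alternative 1 | 4-methoxy-2-(methoxymethoxy)-6-({[tri(propan-2-yl)silyl]oxy}methyl)phenyl methyl carbonate | COC(=O)Oc1c(CO[Si](C(C)C)(C(C)C)C(C)C)cc(OC)cc1OCOC
A3 | alternative 1 | methyl 2-[4-methoxy-2-(methoxymethoxy)-6-({[tri(propan-2-yl)silyl]oxy}methyl)phenoxy]-6-(methoxymethoxy)-4-methylbenzoate | COC(=O)c1c(OCOC)cc(C)cc1Oc1c(CO[Si](C(C)C)(C(C)C)C(C)C)cc(OC)cc1OCOC
A4 | alternative 1 | 4-methoxy-2-(methoxymethoxy)-6-({[tri(propan-2-yl)silyl]oxy}methyl)phenol | COCOc1cc(OC)cc(CO[Si](C(C)C)(C(C)C)C(C)C)c1O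
A5 | alternative 2 | methyl 2-{[(1E)-4-diazo-3-oxo-2-({[tri(propan-2-yl)silyl]oxy}methyl)but-1-en-1-yl]oxy}-6-(methoxymethoxy)-4-methylbenzoate | O=C(C=[N+]=[N-])/C(CO[Si](C(C)C)(C(C)C)C(C)C)=C/Oc1cc(C)cc(OCOC)c1C(=O)OC
A6 | alternative 2 | methoxyacetylene (methoxyethyne) | COC#C
A7 | alternative 2 | methyl 2-[2-hydroxy-4-methoxy-6-({[tri(propan-2-yl)silyl]oxy}methyl)phenoxy]-6-(methoxymethoxy)-4-methylbenzoate | COc1cc(O)c(Oc2cc(C)cc(OCOC)c2C(=O)OC)c(CO[Si](C(C)C)(C(C)C)C(C)C)c1
A8 | alternative 3 | methyl 4-[4-methoxy-2-(methoxymethoxy)-6-({[tri(propan-2-yl)silyl]oxy}methyl)phenoxy]-6-methyl-2-oxo-2H-pyran-3-carboxylate | COC(=O)C1=C(Oc2c(CO[Si](C(C)C)(C(C)C)C(C)C)cc(OC)cc2OCOC)C=C(C)OC1=O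
A9 | alternative 3 | ketene bis(trimethylsilyl) acetal, [ethene-1,1-diylbis(oxy)]bis(trimethylsilane) | C=C(O[Si](C)(C)C)O[Si](C)(C)C
A10 | alternative 3 | methyl 2-hydroxy-6-[4-methoxy-2-(methoxymethoxy)-6-({[tri(propan-2-yl)silyl]oxy}methyl)phenoxy]-4-methylbenzoate | COC(=O)c1c(O)cc(C)cc1Oc1c(CO[Si](C(C)C)(C(C)C)C(C)C)cc(OC)cc1OCOC
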